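Start with a tank whose outflow is proportional to its level: the fraction of the charge still inside falls as exp(−t/τ), and one reading is enough to give τ. A short meeting took up the flasks below and what was asked of them.

| flask | E | J | temperature | remark | time |
|---|---|---|---|---|---|
| birch | 2.2 M | 0.45 M | 25 °C | run made earlier |  |
| Friday's | 1.5 M | 0.450 M | 5 °C |  | 30 h |
| Sunday's | 1.5 M | 0.450 M | 45 °C |  | 30 h |
| Tuesday's | 1.5 M | 0.450 M | 25 °C |  | 30 h |
| Monday's | 1.5 M | 0.450 M | 40 °C |  | 30 h |
| Saturday's | 1.5 M | 0.450 M | −15 °C |  | 30 h |
| Thursday's | 1.5 M | 0.450 M | 55 °C |  | 30 h |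

birch run (percent of the E charged)

| time / h | Z / % | E / % |
|---|---|---|
| 1.50 | 4 | 75 |
| 3.00 | 8 | 62 |
| 5.00 | 16 | 45 |
| 6.00 | 26 | 36 |
| 8.00 | 31 | 25 |
| 10.0 | 33 | 20 |

(scatter of a reading: 2 percentage points)

- the numbers in the tables scatter with a standard deviation of 2 percentage points
- the earlier runs do not show what temperature does; that part of a forecast is a guess

1. the flasks put in order of amount of Z, in percent of the E charged, best first, at 30 h (Friday's / Sunday's / Tuesday's / Monday's / Saturday's / Thursday's)
2. the same order at 10 d (Friday's / Sunday's / Tuesday's / Monday's / Saturday's / Thursday's)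
3. the amount of Z, in percent of the E charged of the flask you put first, at 30 h
4. the amount of Z, in percent of the E charged of the flask you put last, at 30 h

The secretary opened with the birch run and proposed treating E as that tank. The fraction of E left in birch at 10.0 h was read as 20%, which gave, as a reading with that reading's scatter, 6.21 h as the time constant of E, the first-order time in which the fraction of E left shrinks by the natural factor e. As a check, she reported that this value gave 44.7% at 5.00 h, against the birch reading of 45%.

She then argued that Tuesday's, at the temperature and J of birch, runs for 4.83 time constants, a time much longer than τ, so its fraction of E left at 30 h should be 0.800%. She added that this assumed the fraction did not depend on the charge of E, which birch, with its one charge, could not test, and she committed herself to no figure for Z.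

The forecaster then gave Tuesday's > Monday's > Sunday's > Thursday's > Friday's > Saturday's at 30 h and Friday's > Tuesday's > Monday's > Sunday's > Thursday's > Saturday's at 10 d, with 42% of Z in Tuesday's and 1% in Saturday's at 30 h, holding that “the ceiling is near 40%”.

The flasks gave Tuesday's > Monday's > Sunday's > Thursday's > Friday's > Saturday's at 30 h and Friday's > Tuesday's > Monday's > Sunday's > Thursday's > Saturday's at 10 d, with 50.2% of Z in Tuesday's and 0% in Saturday's at 30 h.

    E ⇌ G (K = 50.0, k = 0.169 h⁻¹, Ea = 103 kJ mol⁻¹, ΔH = −47.0 kJ mol⁻¹)
    G ⇌ Z (K = 1.57, k = 0.189 h⁻¹, Ea = 102 kJ mol⁻¹, ΔH = −47.0 kJ mol⁻¹)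
    G + J → D (k = 0.0570 L mol⁻¹ h⁻¹, Ea = 61.0 kJ mol⁻¹)
    (constants at 25 °C)

Both forecast orders stood, while Tuesday's Z came out 8.2 percentage points above the forecast's figure. Tuesday's held 1.28% of its E at 30 h, where the time constant had said 0.800%. The neighbouring flask is Tuesday's with 1.8 M of J in place of 0.450 M. The time constant has no J in it, so the same reckoning gives 0.800% of E at 30 h there, and the neighbour holds 1.00%. The neighbour's Z is 29.9% and its D 52.7%, where Tuesday's holds Z 50.2% and D 17.1%.

(The earlier runs and the new flask stem from a simulated flask from invented constants.)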